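**Retrosynthetic overview**

1. Locants: cyclopropane C1 (CH3, pyranone), C2 (H), C3 (CH3); cyclopentene C3–C4(H)=C5(CH3)–C6(H, side chain)–C2. The enone is taken back to an (R)-allylic silyl ether (lower oxidation level), and the methoxypyranone to a triketide built on a C1 carbaldehyde.
2. The carbaldehyde is disconnected in one flask into an alkenyl iodide (C5, C6, side chain) and a chiral 5-amino-2,4-dimethylpenta-2,4-dienal (aldehyde carbon = C4). C4–C5 forms by 1,2-addition; C2–C6 (4π conrotatory) and C1–C3 (3-exo) then form from the trienyl iminium ion.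
3. Enabling feature: with C1 as the α-carbon of an iminium group, C2–C3–C4–C5–C6 of the cyclopentene is a pentadienyl cation, so the bicyclo[3.1.0]hex-2-ene is the formal intramolecular [4+2] isomer of a 2,4,6-trimethylhexatriene. The 1,3-dimethyl five-carbon run CHO–C1–C2–C3–C4 is the ring-opened skeleton of 3,5-dimethylpyridine.
4. The aminodienal comes from 3,5-dimethylpyridine (Zincke ring opening, then amine exchange with a recoverable (S)-prolinol-derived amine). The alkenyl iodide comes from pent-1-en-3-one and propyne.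
5. Ring order: cyclopentene, then cyclopropane (same step), pyranone last.

Key step: step 9

Remark: the (R) configuration of the side-chain carbinol (set in step 2) is immaterial to the target because step 15 oxidises it; it is kept defined so that every intermediate is one diastereomer and the facial selectivity of step 9 can be read as a diastereomer ratio.

**Route**

Step 1
Reactants: 1 pent-1-en-3-one
Product: 3 2-bromopent-1-en-3-one, via 1,2-dibromopentan-3-one 2 (not isolated)
Conditions: Br2, CH2Cl2, 0 °C; then Et3N, 0 °C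
Reagents that add atoms: bromine BrBr
Why: Bromination of the enone double bond followed by base-induced loss of HBr from the α-position (bromination–dehydrobromination) should give the α-bromo enone.

Step 2
Reactants: 3 2-bromopent-1-en-3-one
Product: 4 (3R)-2-bromopent-1-en-3-ol
Conditions: (S)-1-methyl-3,3-diphenyltetrahydro-1H,3H-pyrrolo[1,2-c][1,3,2]oxazaborole (10 mol%), BH3·SMe2, THF, −20 °C
Reagents that add atoms: none
Why: Corey–Bakshi–Shibata reduction, in which the 1-bromovinyl group acts as the large substituent so that hydride is delivered to one carbonyl face and the (R)-carbinol, a bystander stereocentre, should result.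

Step 3
Reactants: 4 (3R)-2-bromopent-1-en-3-ol
Product: 5 (3R)-2-bromopent-1-en-3-yl triisopropylsilyl ether
Conditions: i-Pr3SiOTf, 2,6-lutidine, CH2Cl2, 0 °C
Reagents that add atoms: triisopropylsilyl trifluoromethanesulfonate CC(C)[Si](C(C)C)(C(C)C)OS(=O)(=O)C(F)(F)F
Why: Silylation of the secondary allylic alcohol gives an ether chosen to survive organolithium, acid, DBU and methyl triflate steps.

Step 4
Reactants: 5 (3R)-2-bromopent-1-en-3-yl triisopropylsilyl ether; 6 propyne
Product: 7 (5R)-4-methylidenehept-2-yn-5-yl triisopropylsilyl ether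
Conditions: Pd(PPh3)2Cl2 (5 mol%), CuI (10 mol%), Et3N, THF, 40 °C, sealed tube
Reagents that add atoms: none
Why: Sonogashira coupling of the 1,1-disubstituted vinyl bromide with propyne should install C5 with its methyl group and C6.

Step 5
Reactants: 7 (5R)-4-methylidenehept-2-yn-5-yl triisopropylsilyl ether
Product: 9 (2E,5R)-2-iodo-4-methylidenehept-2-en-5-yl triisopropylsilyl ether, via alkenylzirconocene chloride 8 (not isolated)
Conditions: Cp2Zr(H)Cl, THF, rt to 40 °C; then I2, 0 °C
Reagents that add atoms: iodine II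
Why: Syn hydrozirconation should place zirconium on the less hindered methyl-bearing alkyne carbon (thermodynamic regiocontrol), and iodinolysis with retention then fixes the (E)-C5=C6 geometry that later keeps the side chain outside the cyclising cation.

Step 6
Reactants: 10 3,5-dimethylpyridine; 11 1-chloro-2,4-dinitrobenzene
Product: 12 1-(2,4-dinitrophenyl)-3,5-dimethylpyridinium chloride
Conditions: acetone, reflux
Reagents that add atoms: none
Why: Nucleophilic aromatic substitution by the pyridine nitrogen gives the activated pyridinium salt of the Zincke reaction.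

Step 7
Reactants: 12 1-(2,4-dinitrophenyl)-3,5-dimethylpyridinium chloride
Product: 14 (2E,4E)-5-(dimethylamino)-2,4-dimethylpenta-2,4-dienal, via pentamethine iminium chloride 13 (not isolated)
Conditions: Me2NH (2.5 equiv), EtOH, 0 °C to rt; then aq. NaOH, rt
Reagents that add atoms: dimethylamine CNC; sodium hydroxide [Na+].[OH-]
Why: Zincke ring opening (amine addition at C2 of the pyridinium, electrocyclic ring opening, expulsion of 2,4-dinitroaniline) and hydrolysis of one terminus of the pentamethine salt should give the push-pull dienal as the thermodynamically preferred (E,E) isomer.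

Step 8
Reactants: 14 (2E,4E)-5-(dimethylamino)-2,4-dimethylpenta-2,4-dienal; 15 (S)-2-[diphenyl(trimethylsilyloxy)methyl]pyrrolidine
Product: 16 (2E,4E)-5-[(2S)-2-{diphenyl[(trimethylsilyl)oxy]methyl}pyrrolidin-1-yl]-2,4-dimethylpenta-2,4-dienal
Conditions: AcOH (10 mol%), toluene, 80 °C, N2 sweep
Reagents that add atoms: none
Why: Amine exchange on a vinylogous formamide (conjugate addition–elimination at the amino-bearing carbon) should be driven to 16 by loss of volatile dimethylamine.

Step 9
Reactants: 9 (2E,5R)-2-iodo-4-methylidenehept-2-en-5-yl triisopropylsilyl ether; 16 (2E,4E)-5-[(2S)-2-{diphenyl[(trimethylsilyl)oxy]methyl}pyrrolidin-1-yl]-2,4-dimethylpenta-2,4-dienal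
Product: 21 (1S,4R,5R,6S)-1,3,6-trimethyl-4-[(3R)-3-(triisopropylsilyloxy)pent-1-en-2-yl]bicyclo[3.1.0]hex-2-ene-6-carbaldehyde, via alkenyllithium 17 (not isolated), via lithium alkoxide adduct 18 (not isolated), via trienyl iminium trifluoroacetate 19 (not isolated), via cyclopropyl iminium trifluoroacetate 20 (not isolated)
Conditions: 9, t-BuLi (2 equiv), Et2O, −78 °C; then 16, THF, −78 °C; then (CF3CO)2O, 2,6-lutidine, −78 to 0 °C; then H2O/NaHCO3, THF, rt
Reagents that add atoms: water O
Why: Proposed new method: the alkenyllithium 17 adds 1,2 to the aldehyde of the vinylogous formamide 16 (new C4–C5 bond) and O-trifluoroacetylation lets the doubly allylic ester ionise with nitrogen assistance to the trienyl iminium ion 19, the covalent counterpart of a Lewis-acid-bound 2,4,6-trimethyltrienal in which C2, C4 and C6 carry the positive charge. Its C2–C6 pentadienyl cation closes the cyclopentene by thermal 4π conrotatory electrocyclisation (new C2–C6 bond), and the dienamine carbon C1 then captures C3 of the 1,3-dimethylallyl cation by 3-exo closure (new C1–C3 bond, cyclopropane), which leaves the C4=C5 double bond and iminium 20 that water hydrolyses with release of amine 15. The closest known reaction types are the one-flask organolithium addition, ionisation and Nazarov cyclisation steered by a traceless chiral auxiliary, the Lewis-acid-catalysed cycloisomerisation of trienyl carbonyl compounds to bicyclo[3.1.0]hex-2-enes, and the addition–transposition of organolithiums on Zincke aldehydes; iminium activation replaces the Lewis acid. Relative configuration is mechanistic: C1 and the side chain both lie outside the U-shaped cation so conrotation sets them trans at C2 and C6, the cyclopropane can only form on the face of C2 that carries C1 (cis fusion, C3), and the bulky aminovinyl group rather than CH3 takes the exo position at C1. Absolute configuration comes from the (S)-diarylprolinol ether, whose CPh2(OSiMe3) group in the (E)-iminium with the extended geometry inherited from 16 covers the Si face of C2, so that C6 bonds to its Re face. The step needs five-ring (C2–C6) rather than six-ring (C1–C6) closure and the (Z)-C3=C4 rotamer: the cationic manifold favours the 4π path as in the Lewis acid precedent, and the low rotation barriers of the delocalised cation let the E and Z forms interconvert so that the U-shaped one is drained.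

Step 10
Reactants: 21 the bicyclic carbaldehyde; 22 methyl 2-methyl-3-oxopentanoate
Product: 24 methyl 5-hydroxy-2,4-dimethyl-3-oxo-5-{(1S,4R,5R,6S)-1,3,6-trimethyl-4-[(3R)-3-(triisopropylsilyloxy)pent-1-en-2-yl]bicyclo[3.1.0]hex-2-en-6-yl}pentanoate (mixture of epimers at the three chain stereocentres), via sodium lithium dianion 23 (not isolated)
Conditions: 22, NaH then n-BuLi, THF, 0 °C; then 21, −78 °C
Reagents that add atoms: none
Why: γ-Selective aldol addition of the β-keto ester dianion to the non-enolisable aldehyde should give the adduct, whose new stereocentres are removed in steps 11 and 12.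

Step 11
Reactants: 24 the δ-hydroxy-β-keto ester
Product: 25 methyl 2,4-dimethyl-3,5-dioxo-5-{(1S,4R,5R,6S)-1,3,6-trimethyl-4-[(3R)-3-(triisopropylsilyloxy)pent-1-en-2-yl]bicyclo[3.1.0]hex-2-en-6-yl}pentanoate
Conditions: Dess–Martin periodinane, NaHCO3, CH2Cl2, rt
Reagents that add atoms: none
Why: Dess–Martin oxidation of the secondary alcohol gives the β,δ-diketo ester without touching the alkenes or the silyl ether.

Step 12
Reactants: 25 the β,δ-diketo ester
Product: 26 4-hydroxy-3,5-dimethyl-6-{(1S,4R,5R,6S)-1,3,6-trimethyl-4-[(3R)-3-(triisopropylsilyloxy)pent-1-en-2-yl]bicyclo[3.1.0]hex-2-en-6-yl}-2H-pyran-2-one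
Conditions: DBU, toluene, 60 °C
Reagents that add atoms: none
Why: Base-mediated lactonisation of the δ-enol oxygen onto the ester (6-exo-trig acyl substitution) should close the pyranone ring with loss of methanol.

Step 13
Reactants: 26 the 4-hydroxy-2-pyranone
Product: 27 2-methoxy-3,5-dimethyl-6-{(1S,4R,5R,6S)-1,3,6-trimethyl-4-[(3R)-3-(triisopropylsilyloxy)pent-1-en-2-yl]bicyclo[3.1.0]hex-2-en-6-yl}-4H-pyran-4-one
Conditions: MeOTf, CH2Cl2, 0 °C to rt; then aq. NaHCO3
Reagents that add atoms: methyl trifluoromethanesulfonate COS(=O)(=O)C(F)(F)F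
Why: Kinetic O-methylation of the neutral hydroxypyranone at the more nucleophilic lactone carbonyl oxygen, followed by proton loss, should give the 2-methoxy-4-pyranone rather than its 4-methoxy-2-pyranone isomer.

Step 14
Reactants: 27 the silyl-protected methoxypyranone
Product: 28 6-{(1S,4R,5R,6S)-4-[(3R)-3-hydroxypent-1-en-2-yl]-1,3,6-trimethylbicyclo[3.1.0]hex-2-en-6-yl}-2-methoxy-3,5-dimethyl-4H-pyran-4-one
Conditions: Bu4NF, THF, 0 °C to rt
Reagents that add atoms: none
Why: Fluoride-induced desilylation frees the allylic alcohol while the pyranone and the bicyclic core are inert to fluoride.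

Step 15
Reactants: 28 the allylic alcohol
Product: 29 2-methoxy-3,5-dimethyl-6-[(1S,4R,5R,6S)-1,3,6-trimethyl-4-(3-oxopent-1-en-2-yl)bicyclo[3.1.0]hex-2-en-6-yl]-4H-pyran-4-one (CNP0260557.1)
Conditions: Dess–Martin periodinane, NaHCO3, CH2Cl2, 0 °C
Reagents that add atoms: none
Why: Buffered Dess–Martin oxidation of the allylic alcohol should give the α-methylene ketone last and under non-basic conditions, so that the exocyclic alkene does not move into conjugation and the C6 stereocentre is kept.

**Compound list**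

1 | pent-1-en-3-one | C=CC(=O)CC | starting material
2 | 1,2-dibromopentan-3-one (not isolated) | BrCC(Br)C(=O)CC | intermediate
3 | 2-bromopent-1-en-3-one | C=C(Br)C(=O)CC | intermediate
4 | (3R)-2-bromopent-1-en-3-ol | C=C(Br)[C@H](O)CC | intermediate
5 | (3R)-2-bromopent-1-en-3-yl triisopropylsilyl ether | C=C(Br)[C@H](O[Si](C(C)C)(C(C)C)C(C)C)CC | intermediate
6 | propyne | CC#C | starting material
7 | (5R)-4-methylidenehept-2-yn-5-yl triisopropylsilyl ether | CC#CC(=C)[C@H](O[Si](C(C)C)(C(C)C)C(C)C)CC | intermediate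
8 | alkenylzirconocene chloride from 7, zirconium on the methyl-bearing carbon (not isolated) | C/C(=C\C(=C)[C@H](O[Si](C(C)C)(C(C)C)C(C)C)CC)[Zr](Cl)(C1C=CC=C1)C1C=CC=C1 | intermediate
9 | (2E,5R)-2-iodo-4-methylidenehept-2-en-5-yl triisopropylsilyl ether | C/C(I)=C\C(=C)[C@H](O[Si](C(C)C)(C(C)C)C(C)C)CC | intermediate
10 | 3,5-dimethylpyridine | Cc1cncc(C)c1 | starting material
11 | 1-chloro-2,4-dinitrobenzene | Clc1ccc(cc1[N+](=O)[O-])[N+](=O)[O-] | starting material
12 | 1-(2,4-dinitrophenyl)-3,5-dimethylpyridinium chloride | Cc1cc(C)c[n+](c1)-c1ccc(cc1[N+](=O)[O-])[N+](=O)[O-].[Cl-] | intermediate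
13 | [(2E,4E)-5-(dimethylamino)-2,4-dimethylpenta-2,4-dienylidene]dimethylammonium chloride (not isolated) | CN(C)/C=C(C)/C=C(C)/C=[N+](C)C.[Cl-] | intermediate
14 | (2E,4E)-5-(dimethylamino)-2,4-dimethylpenta-2,4-dienal | CN(C)/C=C(C)/C=C(C)/C=O | intermediate
15 | (S)-2-[diphenyl(trimethylsilyloxy)methyl]pyrrolidine (recoverable auxiliary) | C[Si](C)(C)OC(c1ccccc1)(c1ccccc1)[C@@H]1CCCN1 | starting material
16 | (2E,4E)-5-[(2S)-2-{diphenyl[(trimethylsilyl)oxy]methyl}pyrrolidin-1-yl]-2,4-dimethylpenta-2,4-dienal | O=C/C(C)=C/C(C)=C/N1CCC[C@H]1C(O[Si](C)(C)C)(c1ccccc1)c1ccccc1 | intermediate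
17 | alkenyllithium from 9, lithium in place of iodine with retention (not isolated) | C/C([Li])=C\C(=C)[C@H](O[Si](C(C)C)(C(C)C)C(C)C)CC | intermediate
18 | lithium alkoxide of the doubly allylic carbinol from 17 and 16, both epimers at the carbinol carbon (not isolated) | [Li+].[O-]C(/C(C)=C/C(C)=C/N1CCC[C@H]1C(O[Si](C)(C)C)(c1ccccc1)c1ccccc1)/C(C)=C/C(=C)[C@H](O[Si](C(C)C)(C(C)C)C(C)C)CC | intermediate
19 | trienyl iminium trifluoroacetate, drawn as the reactive (Z)-C3=C4 form (not isolated) | [O-]C(=O)C(F)(F)F.C(=[N+]1CCC[C@H]1C(O[Si](C)(C)C)(c1ccccc1)c1ccccc1)/C(C)=C/C(C)=C\C(C)=C\C(=C)[C@H](O[Si](C(C)C)(C(C)C)C(C)C)CC | intermediate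
20 | cyclopropyl iminium trifluoroacetate of 21 with amine 15 (not isolated) | [O-]C(=O)C(F)(F)F.C=C([C@H](O[Si](C(C)C)(C(C)C)C(C)C)CC)[C@H]1C(C)=C[C@@]2(C)[C@@H]1[C@]2(C)C=[N+]1CCC[C@H]1C(O[Si](C)(C)C)(c1ccccc1)c1ccccc1 | intermediate
21 | (1S,4R,5R,6S)-1,3,6-trimethyl-4-[(3R)-3-(triisopropylsilyloxy)pent-1-en-2-yl]bicyclo[3.1.0]hex-2-ene-6-carbaldehyde | C=C([C@H](O[Si](C(C)C)(C(C)C)C(C)C)CC)[C@H]1C(C)=C[C@@]2(C)[C@@H]1[C@]2(C)C=O | intermediate
22 | methyl 2-methyl-3-oxopentanoate | CCC(=O)C(C)C(=O)OC | starting material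
23 | sodium lithium dianion of 22 (not isolated) | [Na+].[Li+].C[CH-]C(=O)[C-](C)C(=O)OC | intermediate
24 | methyl 5-hydroxy-2,4-dimethyl-3-oxo-5-(bicyclic core)pentanoate, epimers at the chain stereocentres | C=C([C@H](O[Si](C(C)C)(C(C)C)C(C)C)CC)[C@H]1C(C)=C[C@@]2(C)[C@@H]1[C@]2(C)C(O)C(C)C(=O)C(C)C(=O)OC | intermediate
25 | methyl 2,4-dimethyl-3,5-dioxo-5-(bicyclic core)pentanoate | C=C([C@H](O[Si](C(C)C)(C(C)C)C(C)C)CC)[C@H]1C(C)=C[C@@]2(C)[C@@H]1[C@]2(C)C(=O)C(C)C(=O)C(C)C(=O)OC | intermediate
26 | 4-hydroxy-3,5-dimethyl-6-(bicyclic core)-2H-pyran-2-one | C=C([C@H](O[Si](C(C)C)(C(C)C)C(C)C)CC)[C@H]1C(C)=C[C@@]2(C)[C@@H]1[C@]2(C)c1oc(=O)c(C)c(O)c1C | intermediate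
27 | 2-methoxy-3,5-dimethyl-6-{(1S,4R,5R,6S)-1,3,6-trimethyl-4-[(3R)-3-(triisopropylsilyloxy)pent-1-en-2-yl]bicyclo[3.1.0]hex-2-en-6-yl}-4H-pyran-4-one | C=C([C@H](O[Si](C(C)C)(C(C)C)C(C)C)CC)[C@H]1C(C)=C[C@@]2(C)[C@@H]1[C@]2(C)c1oc(OC)c(C)c(=O)c1C | intermediate
28 | 6-{(1S,4R,5R,6S)-4-[(3R)-3-hydroxypent-1-en-2-yl]-1,3,6-trimethylbicyclo[3.1.0]hex-2-en-6-yl}-2-methoxy-3,5-dimethyl-4H-pyran-4-one | C=C([C@H](O)CC)[C@H]1C(C)=C[C@@]2(C)[C@@H]1[C@]2(C)c1oc(OC)c(C)c(=O)c1C | intermediate
29 | 2-methoxy-3,5-dimethyl-6-[(1S,4R,5R,6S)-1,3,6-trimethyl-4-(3-oxopent-1-en-2-yl)bicyclo[3.1.0]hex-2-en-6-yl]-4H-pyran-4-one | C=C(C(=O)CC)[C@H]1C(C)=C[C@@]2(C)[C@@H]1[C@]2(C)c1oc(OC)c(C)c(=O)c1C | target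

**Step count and risks**

Total step count: 15. Longest linear sequence: 12 steps (steps 1–5 and 9–15).

Steps most likely to fail:

1. Step 9 (Proposed new method). The delocalised trienyl iminium ion may be too stabilised to undergo the 4π closure, may be hydrolysed to the open trienal before it closes, may close with poor facial selectivity, or the cyclopropyl iminium ion may reopen before hydrolysis. Fallback with known chemistry, setting out from 9 and returning at 21: prop-2-yn-1-ol is converted by CuI-catalysed anti-methylmagnesiation (MeMgBr) and iodinolysis into (Z)-3-iodo-2-methylprop-2-en-1-ol F1, which one-pot MnO2 oxidation and Wittig olefination with Ph3P=C(CH3)CO2Et should turn into ethyl (2E,4Z)-5-iodo-2,4-dimethylpenta-2,4-dienoate F2. Negishi coupling of F2 with the alkenylzinc chloride made from 9 (t-BuLi, ZnCl2, then Pd(PPh3)4, THF) should give ethyl (2E,4Z,6E,9R)-2,4,6-trimethyl-8-methylidene-9-(triisopropylsilyloxy)undeca-2,4,6-trienoate F3. (i-Bu)2AlH reduction gives (2E,4Z,6E,9R)-2,4,6-trimethyl-8-methylidene-9-(triisopropylsilyloxy)undeca-2,4,6-trien-1-ol F4, and MnO2 oxidation gives (2E,4Z,6E,9R)-2,4,6-trimethyl-8-methylidene-9-(triisopropylsilyloxy)undeca-2,4,6-trienal F5. Me2AlCl-catalysed cycloisomerisation of F5 in CH2Cl2, the known Lewis acid version of the same ring construction, should give 21 together with (1R,4S,5S,6R)-1,3,6-trimethyl-4-[(3R)-3-(triisopropylsilyloxy)pent-1-en-2-yl]bicyclo[3.1.0]hex-2-ene-6-carbaldehyde F6. The (R)-silyloxy stereocentre makes the two diastereomers separable by chromatography, and 21 re-enters the route at step 10.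

2. Step 8. Amine exchange may stall because the α-branched amine 15 must attack a carbon flanked by the 4-methyl group, and prolonged heating with acid may cause loss of the trimethylsilyl ether. Fallback, setting out from 14 and returning at 16: aqueous NaOH hydrolysis of 14 should give sodium (1E,3E)-2,4-dimethyl-5-oxopenta-1,3-dien-1-olate F7, which is condensed at room temperature in ethanol with the hydrochloride of 15 (enaminone formation from a vinylogous acid) to give 16.

3. Step 7. Ring opening may fail because amine attack at C2 of the pyridinium is slowed by the adjacent 3-methyl group, so that substitution at the dinitrophenyl carbon, which returns 3,5-dimethylpyridine, competes. Fallback, setting out from 10 and returning at 14: N-sulfonation of 10 with the SO3–dioxane complex should give 3,5-dimethylpyridinium-1-sulfonate F8; cold aqueous KOH opens the ring to potassium (1E,3E)-2,4-dimethyl-5-oxopenta-1,3-dien-1-olate F9, and condensation with dimethylammonium chloride gives 14.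

**Further compounds**

F1 | step 9 | (Z)-3-iodo-2-methylprop-2-en-1-ol | OC/C(C)=C\I
F2 | step 9 | ethyl (2E,4Z)-5-iodo-2,4-dimethylpenta-2,4-dienoate | CCOC(=O)/C(C)=C/C(C)=C\I
F3 | step 9 | ethyl (2E,4Z,6E,9R)-2,4,6-trimethyl-8-methylidene-9-(triisopropylsilyloxy)undeca-2,4,6-trienoate | CCOC(=O)/C(C)=C/C(C)=C\C(C)=C\C(=C)[C@H](O[Si](C(C)C)(C(C)C)C(C)C)CC
F4 | step 9 | (2E,4Z,6E,9R)-2,4,6-trimethyl-8-methylidene-9-(triisopropylsilyloxy)undeca-2,4,6-trien-1-ol | OC/C(C)=C/C(C)=C\C(C)=C\C(=C)[C@H](O[Si](C(C)C)(C(C)C)C(C)C)CC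
F5 | step 9 | (2E,4Z,6E,9R)-2,4,6-trimethyl-8-methylidene-9-(triisopropylsilyloxy)undeca-2,4,6-trienal | O=C/C(C)=C/C(C)=C\C(C)=C\C(=C)[C@H](O[Si](C(C)C)(C(C)C)C(C)C)CC
F6 | step 9 | (1R,4S,5S,6R)-1,3,6-trimethyl-4-[(3R)-3-(triisopropylsilyloxy)pent-1-en-2-yl]bicyclo[3.1.0]hex-2-ene-6-carbaldehyde | C=C([C@H](O[Si](C(C)C)(C(C)C)C(C)C)CC)[C@@H]1C(C)=C[C@]2(C)[C@H]1[C@@]2(C)C=O
F7 | step 8 | sodium (1E,3E)-2,4-dimethyl-5-oxopenta-1,3-dien-1-olate | [Na+].[O-]/C=C(C)/C=C(C)/C=O
F8 | step 7 | 3,5-dimethylpyridinium-1-sulfonate | Cc1cc(C)c[n+](c1)S(=O)(=O)[O-]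
F9 | step 7 | potassium (1E,3E)-2,4-dimethyl-5-oxopenta-1,3-dien-1-olate | [K+].[O-]/C=C(C)/C=C(C)/C=O
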